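## Structural features

The target is a labdane-type diterpenoid acid: a trans-fused decalin in which ring A (C1–C5 and C10) and ring B (C5–C10) share the C5–C10 bond, with the angular methyl C20 on C10 (its face is called β below) and H5 on the α face. Ring B holds a tetrasubstituted C8=C9 alkene that carries methyl C17 on C8 and, on C9, the chain C11H2–C12H2–C13(CH3)=C14H–C15O2H with (E) geometry. Four stereocentres stand in a row: C3 (axial 3α isovalerate), quaternary C4 (α-methyl C18 and β-CH2O C19, the latter acylated by the second isovalerate), C5, and C6 (axial 6β hydroxyl); C5 is wedged between the quaternary carbons C4 and C10. The free 6β-hydroxyl is syn-axial to both C19 and C20, which makes it hard to acylate, and it is homoallylic to the tetrasubstituted alkene, so strong acid threatens dehydration and alkene migration. Two saturated esters must survive the unmasking of the C15 acid, and at the ketone oxidation level the C6 carbonyl and the C8=C9 alkene form a β,γ-enone whose C7 hydrogens are acidic, so the alkene can slip into conjugation. The real difficulty is the congested C4–C5–C10–C9 region together with the need to tell three oxygens (O3, O6, O19) apart, one of which (O3) is epimeric to what the simplest chiral ring A building block delivers. The key step uses the unit C6(=O)–C7H2–C8(CH3)=C9 of the 6-ketone: such a β,γ-unsaturated ketone is what a 1,3-acyl shift makes from a 2-isopropenylcyclobutanone whose four-membered ring consists of C5, C6, C9 and C10 and is fused to ring A.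

## Logic of the disconnections

30 ⇒ 29 ⇒ 28: the O–C bond of the C15 ester is cut. The acid stays masked as a tert-butyl ester to the end because a free acid would interfere with the organozinc and hydride steps. The forward cleavage must spare two isovalerates, a homoallylic alcohol and a tetrasubstituted alkene, so a non-protic silyl triflate method is required, not strong acid or hydroxide.

28 ⇒ 27: the two acyl C–O bonds at O3 and O19 are cut. Both esters are the same, so one acylation serves and the problem shrinks to a triol. The forward step must leave the 6β-hydroxyl, which is syn-axial to C19 and C20, untouched.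

27 ⇒ 26 ⇒ 25: the O19–Si bond and the C3–H and C6–H bonds are cut. Both carbinols are axial and both arise by equatorial hydride delivery, so one bulky hydride can set C3 and C6 together from 25. The gain is that the building block may carry the easily accessible 3β configuration and be corrected late. The demand is face selectivity at two hindered ketones and tolerance of the enoate.

25 ⇒ 24 ⇒ 23: the oxidation level at C3 and the O3–Si bond are adjusted. This requires two silyl groups that can be told apart (triethylsilyl on O3, tert-butyldimethylsilyl on the neopentyl O19) and a neutral oxidant that leaves the β,γ-enone in place.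

23 ⇒ 22 + 21, 22 ⇒ 19, 19 ⇒ 18, 21 ⇒ 20: the C12–C13 bond is cut. An sp3–sp2 cross-coupling is convergent and takes the (E) geometry from 21, which comes in one step from 20. The organometallic at C12 must coexist with the C6 ketone, hence zinc, reached from the chloride of 18 by halide exchange.

18 ⇒ 17 ⇒ 16: the C6–C7 bond is cut. Reversing the 1,3-acyl shift reconnects C6 to C9 and contracts ring B to a cyclobutanone spanning C5, C6, C9 and C10 with an isopropenyl group (C8, C7, C17) on C9. Ring B, its tetrasubstituted alkene and both alkene substituents are thereby reduced to a [2+2] adduct of ring A. The forward step must cleave C6–C9, recombine at C7 without loss of CO, and then epimerise C5 without moving the alkene.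

16 ⇒ 15 ⇒ 14 + 9, 14 ⇒ 13: the C5–C6 and C9–C10 bonds are cut. A keteniminium ion is electrophilic enough for an unactivated trisubstituted alkene and gives the required regiochemistry (C6 to C5, C9 to C10). The forward step must attack the α face of 9 and form two adjacent quaternary carbons, and the stub on C9 must carry no Lewis-basic oxygen.

13 ⇒ 11 + 12, 11 ⇒ 10: the C9–C11 bond and the amide C–N bond are cut. Deconjugative α-alkylation creates the isopropenyl group and the two-carbon stub in one step from a commodity acid chloride. The forward step must alkylate at the α-carbon and displace bromide, not chloride.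

9 ⇒ 8 ⇒ 7 ⇒ 6: the C5–O bond (through the enol triflate) and the C10–C20 bond are cut. This returns the ring A alkene to a ketone whose only enolisable position is C10. The forward steps need a single enolate regiochemistry, which the quaternary C4 guarantees.

6 ⇒ 5 ⇒ 4 ⇒ 3 ⇒ 1 + 2: the two O–Si bonds, the C3–H bond and the C4–C19 bond are cut. This leads back to a prochiral dione. The forward reduction must select one of two enantiotopic carbonyls and one face, which sets C4 (absolute) and C3 (3β) together.

## Other disconnections considered

Alternative 1: The cut is the C5–C6 bond of ring B.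
- **Forward step:** the achiral aldehyde A1 is a 4-methylcyclohexa-2,5-dienone whose C10 carries the dioxolane-masked C9 ketone and the C8–C7–C6 aldehyde arm. A chiral triazolylidene carbene would turn the C6 aldehyde into an acyl anion equivalent that adds to C5 of one enone arm (intramolecular Stetter reaction). Base equilibration of C5 would then give the trans-fused dione A2.
- **In favour:** ring B, the C6 ketone and the absolute configuration of quaternary C10 would come from an achiral substrate under catalyst control. That is better than the substrate-controlled facial selectivity of step 10. The C5 equilibration would not be endangered by a β,γ-alkene, which is also better. The masked C9 ketone is a natural handle for C17 and the side chain.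
- **Against:** A2 carries none of the ring A decoration. Quaternary C4 with two different one-carbon groups would have to be built by successive alkylations next to C5, with control of which group is β. C3 would need an axial carbinol, C1=C2 would have to be reduced, and three carbonyl groups (C3, C6, masked C9) would have to be differentiated while C6 enolises in competition.
- **Comparison:** on structure, the chosen plan imports C3 and C4 at the outset and adjusts only C5, C6 and C9. On mechanism, alternative 1 is polar and catalyst-controlled, whereas the chosen plan passes through a radical pair. On step economy, alternative 1 is equal or better up to its key step and clearly longer after it.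

Alternative 2: The cuts are C7–C8 and C9–C10.
- **Forward step:** the ring A ethoxydiene A3 (C7=C6(OEt)–C5=C10, with the same C3 and C4 substituents as 9) and ethyl but-2-ynoate A4 would combine in a thermal [4+2] cycloaddition to the cyclohexa-1,4-diene A5.
- **In favour:** two skeletal bonds and ring B form in one step, better than the chosen plan, which needs steps 10 and 11 for three bonds. The regiochemistry is reinforced because the C6 donor ends up para to the C9 ester. The chiral ring A source is the same, so the two plans are equal there. Hydrolysis of the enol ether would create C5 by protonation from the open α face, so the trans fusion might arise without a separate epimerisation, which is better. Conjugation with the C9 ester would hold the alkene at C8=C9, which is also better.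
- **Against:** the diene terminus C10 is fully substituted and A4 is an internal, singly activated alkyne, so forcing conditions would be needed, under which A3 may isomerise. The C9 substituent arrives as an ester, that is, C11 at the wrong oxidation level and without C12. The side chain would need reduction, allylic activation and a C12–C15 fragment, with a risk of allylic transposition.
- **Comparison:** facial selectivity at C10 rests on the C19 arm in both plans, so they are equal there. Alternative 2 avoids photochemistry. Its step count to A3 should match that to 16, but the way from A5 to the target is longer.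

Alternative 3: The cut is C7–C8.
- **Forward step:** in the silyl enol ether A6 the C5 acyl group is present as C6(OSi)=C7H2 and C10 carries methyl and prop-1-ynyl (C9≡C8–C17). Cationic monovalent gold (a phosphine gold chloride activated by a silver salt) would activate the alkyne for 6-endo attack by C7. An iodonium source would capture the C9 vinylgold to give the trans-fused iodo enone A7.
- **In favour:** the conditions are mild and ionic. The trans ring fusion is set before cyclisation, so no epimerisation next to a β,γ-enone is needed, which is better. The C9 iodide would allow the whole C11–C15 chain to be attached in one sp2–sp3 coupling, better than the stub elaboration of steps 12 and 14.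
- **Against:** A6 needs quaternary C10 with methyl and propynyl groups, trans to a C5 acetyl group, on a ring A that already carries C3 and C4. That is a demanding and longer construction. The cyclisation could go 5-exo, the vinylgold could be protonated, or the enol ether could be iodinated directly. The resulting iodide, flanked by C10, is a hindered coupling partner.
- **Comparison:** alternative 3 is shorter after its key step and longer and less certain before it. In the chosen plan, 16 comes in one step from two simple partners. The product skeletons (6-oxo, C8=C9) are equal.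

Key step: step 11

Remarks on the chemistry:
- Labdane numbering is used for all bicyclic compounds, and β is the face of the C10 methyl group.
- 16 is carried as a mixture of C9 epimers, which converge in step 11.
- The two-carbon stub on C9 ends in chlorine and not in an ether oxygen. An ether oxygen four atoms from the amide carbon could close onto the keteniminium carbon in step 10 (five-membered oxonium ion, then loss of the O-substituent).
- The ring A alkene is made through the enol triflate and not through a sulfonylhydrazone, because the only α-hydrogen of 7 is a methine.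
- Simple reagents are assumed to be commercial.

## Route

Step 1
Reactants: 1 2-methylcyclohexane-1,3-dione; 2 formaldehyde (37 % aqueous solution)
Product: 3 2-(hydroxymethyl)-2-methylcyclohexane-1,3-dione
Conditions: aq. CH2O (37 %, excess), H2O, 25 °C
Reagents that add atoms: none
Why: Aldol-type hydroxymethylation of the acidic C2–H of the dione, forming the C4–C19 bond; the product has no enolisable C2–H, so only one CH2OH group can enter, and excess formaldehyde holds the retro-aldol equilibrium on the product side.

Step 2
Reactants: 3 2-(hydroxymethyl)-2-methylcyclohexane-1,3-dione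
Product: 4 2-{[tert-butyl(dimethyl)silyl]oxymethyl}-2-methylcyclohexane-1,3-dione
Conditions: t-BuMe2SiOTf, 2,6-lutidine, CH2Cl2, −78 °C
Reagents that add atoms: tert-butyldimethylsilyl triflate, CC(C)(C)[Si](C)(C)OS(=O)(=O)C(F)(F)F
Why: Silylation of the primary alcohol with a silyl triflate and a weak pyridine base at low temperature should outrun retro-aldol loss of formaldehyde; the CH2OSi arm is later the bulky group that steers steps 3 and 10.

Step 3
Reactants: 4 2-{[tert-butyl(dimethyl)silyl]oxymethyl}-2-methylcyclohexane-1,3-dione
Product: 5 (2S,3S)-2-{[tert-butyl(dimethyl)silyl]oxymethyl}-3-hydroxy-2-methylcyclohexan-1-one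
Conditions: (R)-2-methyl-CBS-oxazaborolidine (20 mol %), catecholborane (1.1 equiv), toluene, −78 °C; then MeOH, aq. NaHCO3
Reagents that add atoms: none
Why: Corey–Bakshi–Shibata reduction used as desymmetrisation of a 2,2-disubstituted 1,3-dione: the (R)-catalyst treats the quaternary carbon as the large group and should give the (S)-carbinol, and of the two enantiotopic carbonyls the one is reduced at which this hydride also arrives anti to the CH2OTBS arm, so catalyst and substrate control are matched for the (2S,3S) isomer (OH cis to CH2OTBS). This sets C3 (3β) and the absolute configuration of C4; one equivalent of hydride at low temperature limits reduction of the second ketone.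

Step 4
Reactants: 5 (2S,3S)-2-{[tert-butyl(dimethyl)silyl]oxymethyl}-3-hydroxy-2-methylcyclohexan-1-one
Product: 6 (2S,3S)-2-{[tert-butyl(dimethyl)silyl]oxymethyl}-2-methyl-3-(triethylsilyloxy)cyclohexan-1-one
Conditions: Et3SiOTf, 2,6-lutidine, CH2Cl2, −78 °C
Reagents that add atoms: triethylsilyl triflate, CC[Si](CC)(CC)OS(=O)(=O)C(F)(F)F
Why: Silylation of the hindered secondary alcohol with the silyl triflate; the triethylsilyl ether blocks retro-aldol cleavage in the enolate steps and can later be removed in the presence of the neopentyl tert-butyldimethylsilyl ether.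

Step 5
Reactants: 6 (2S,3S)-2-{[tert-butyl(dimethyl)silyl]oxymethyl}-2-methyl-3-(triethylsilyloxy)cyclohexan-1-one
Product: 7 (2S,3S,6RS)-2-{[tert-butyl(dimethyl)silyl]oxymethyl}-2,6-dimethyl-3-(triethylsilyloxy)cyclohexan-1-one
Conditions: LiN(i-Pr)2, THF, −78 °C; MeI, −78 → −20 °C
Reagents that add atoms: iodomethane, CI
Why: Enolate alkylation that forms the C10–C20 bond; C4 is quaternary, so only C10 can be deprotonated, and the configuration of the new centre is irrelevant because C10 becomes trigonal in step 6.

Step 6
Reactants: 7 (2S,3S,6RS)-2-{[tert-butyl(dimethyl)silyl]oxymethyl}-2,6-dimethyl-3-(triethylsilyloxy)cyclohexan-1-one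
Product: 8 (5S,6S)-6-{[tert-butyl(dimethyl)silyl]oxymethyl}-2,6-dimethyl-5-(triethylsilyloxy)cyclohex-1-en-1-yl trifluoromethanesulfonate
Conditions: KN(SiMe3)2, THF, −78 °C; PhNTf2, −78 → 0 °C
Reagents that add atoms: N-phenylbis(trifluoromethanesulfonimide), O=S(=O)(N(c1ccccc1)S(=O)(=O)C(F)(F)F)C(F)(F)F
Why: The only α-hydrogen left is the C10 methine, so a single potassium enolate forms and O-sulfonylation gives the C5 enol triflate, as is known for 2,2,6-trisubstituted cyclohexanones. A sulfonylhydrazone (Shapiro) route was avoided because it would require deprotonation of this methine in a doubly α-branched hydrazone.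

Step 7
Reactants: 8 (5S,6S)-6-{[tert-butyl(dimethyl)silyl]oxymethyl}-2,6-dimethyl-5-(triethylsilyloxy)cyclohex-1-en-1-yl trifluoromethanesulfonate
Product: 9 ring A alkene, tert-butyl{[(1S,6S)-1,3-dimethyl-6-(triethylsilyloxy)cyclohex-2-en-1-yl]methoxy}dimethylsilane
Conditions: Pd(OAc)2 (5 mol %), PPh3, HCO2H, n-Bu3N, DMF, 60 °C
Reagents that add atoms: none
Why: Palladium-catalysed formate reduction of an enol triflate (oxidative addition to zerovalent palladium formed in situ, formate exchange, loss of CO2, C–H reductive elimination) replaces OTf by H without moving the alkene and gives the trisubstituted C5=C10 alkene.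

Step 8
Reactants: 10 3-methylbut-2-enoyl chloride
Product: 11 N,N,3-trimethylbut-2-enamide
Conditions: Me2NH (2.2 equiv, THF solution), CH2Cl2, 0 °C
Reagents that add atoms: dimethylamine, CNC
Why: Acylation of a secondary amine by an acid chloride; the dimethylamide is the standard precursor of a keteniminium salt.

Step 9
Reactants: 11 N,N,3-trimethylbut-2-enamide; 12 1-bromo-2-chloroethane
Product: 13 2-(2-chloroethyl)-N,N,3-trimethylbut-3-enamide (racemic)
Conditions: LiN(i-Pr)2, THF–DMPU, −78 °C; then 12, −78 → −20 °C
Reagents that add atoms: none
Why: γ-Deprotonation gives the amide dienolate, which alkylates at the α-carbon (deconjugative alkylation), forming the C9–C11 bond and the isopropenyl group at once; bromide is displaced in preference to chloride, and the racemic C9 centre is irrelevant because C9 becomes trigonal in step 11.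

Step 10
Reactants: 13 2-(2-chloroethyl)-N,N,3-trimethylbut-3-enamide; 9 ring A alkene
Product: 16 cis-fused 9-(2-chloroethyl)-9-isopropenyl cyclobutanone on ring A (5β-H; 10β-CH3; both C9 epimers), via keteniminium triflate 14 (not isolated), via cyclobutaniminium triflate 15 (not isolated)
Conditions: Tf2O, 2,4,6-collidine, ClCH2CH2Cl, −20 → 80 °C; then H2O, 25 °C, NaHCO3 wash
Reagents that add atoms: water, O
Why: Ghosez keteniminium–alkene [2+2] cycloaddition: the electrophilic central carbon (C6) of 14 bonds to the less substituted alkene carbon C5, the tertiary cation at C10 is captured by C9, and water hydrolyses 15 to the cyclobutanone. Addition is suprafacial (cis fusion, H5 and C20 both β) and should occur on the α face, anti to the pseudoaxial C19 CH2OTBS arm, with the equatorial 3β-OTES group leaving that face open; this sets C10. Neither the chlorine-terminated stub nor the silyl ethers offer an oxygen that can reach the keteniminium carbon in a five-membered ring.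

Step 11
Reactants: 16 cis-fused 9-(2-chloroethyl)-9-isopropenyl cyclobutanone on ring A
Product: 18 trans-fused 12-chloro-6-oxo-Δ8(9) decalin (5α-H; 3β-OTES; 19-OTBS), via cis-fused ketone 17 (not isolated)
Conditions: hν (medium-pressure Hg lamp, Pyrex, λ > 300 nm), degassed C6H6, 20 °C, to high but not complete conversion; then DBU (0.3 equiv), 25 °C, stopped when 17 is consumed
Reagents that add atoms: none
Why: Excitation of the cyclobutanone n→π* band leads to Norrish α-cleavage of the strained C6–C9 bond, the one that gives an acyl radical and a tertiary allylic radical spread over C9, C8 and C7; recombination of this singlet pair at the unhindered CH2 terminus C7 forms C6–C7 and the C8=C9 alkene, a formal 1,3-acyl shift that is the known photochemical behaviour of β,γ-unsaturated ketones and of 2-vinylcyclobutanones. Ring B is not closed by a new cyclisation but arises by two-carbon expansion of the four-membered ring (C5, C6, C9, C10) into the six-membered ring C5–C10, driven by release of the cyclobutanone strain. C9 becomes trigonal, so both C9 epimers of 16 converge and the alkene can only lie between C8 and C9. C4 and C10 are untouched and C5 keeps its configuration in 17 (cis fusion, H5 β); the one stereocentre set here is C5 of 18, under thermodynamic control, when DBU enolises the C6 ketone towards C5 and the trans-decalone with H5 α is reached, the usual preference of 6-oxo decalins with an angular methyl group. The step needs recombination at C7 in preference to loss of CO or cycloreversion, which the allylic stabilisation, the solvent cage at 20 °C and the strain-free six-membered product should favour. It also needs C5 to equilibrate while the alkene stays out of conjugation, for which a sub-stoichiometric amine base in benzene and a short contact time are chosen, because the ion pair formed at the more acidic C7 is expected to collapse back at C7. The chloride, the silyl ethers and the isolated alkene do not absorb above 300 nm and are inert to DBU at 25 °C.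

Step 12
Reactants: 18 trans-fused 12-chloro-6-oxo-Δ8(9) decalin
Product: 19 trans-fused 12-iodo-6-oxo-Δ8(9) decalin (3β-OTES; 19-OTBS)
Conditions: NaI (5 equiv), NaHCO3 (cat.), butan-2-one, 80 °C
Reagents that add atoms: sodium iodide, [Na+].[I-]
Why: Finkelstein exchange (SN2) at the unhindered primary C12; ketone, alkene and both silyl ethers are inert to NaI under buffered neutral conditions.

Step 13
Reactants: 20 tert-butyl 3-oxobutanoate
Product: 21 tert-butyl (E)-3-(trifluoromethanesulfonyloxy)but-2-enoate
Conditions: Tf2O, aq. Me4NOH, hexanes, 5–10 °C
Reagents that add atoms: trifluoromethanesulfonic anhydride, O=S(=O)(OS(=O)(=O)C(F)(F)F)C(F)(F)F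
Why: O-Triflation of a β-keto ester through its non-chelated tetramethylammonium enolate is known to give the (E)-enol triflate (OTf trans to the ester), the geometry needed for C13=C14.

Step 14
Reactants: 19 trans-fused 12-iodo-6-oxo-Δ8(9) decalin; 21 tert-butyl (E)-3-(trifluoromethanesulfonyloxy)but-2-enoate
Product: 23 tert-butyl (E)-enoate of the 6-oxo-Δ8(9) decalin (full C11–C15 chain; 3β-OTES; 19-OTBS), via alkylzinc iodide 22 (not isolated)
Conditions: Zn dust (activated with BrCH2CH2Br and Me3SiCl), LiCl, THF, 35 °C; then 21, Pd(PPh3)4 (5 mol %), THF, 25–45 °C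
Reagents that add atoms: none
Why: Negishi sp3–sp2 coupling: zinc inserts into the primary C–I bond in the presence of LiCl, an alkylzinc iodide tolerates the ketone and the silyl ethers, and coupling with the enol triflate at zerovalent palladium proceeds with retention of alkene geometry, forming C12–C13 and the (E)-trisubstituted enoate.

Step 15
Reactants: 23 tert-butyl (E)-enoate of the 6-oxo-Δ8(9) decalin
Product: 24 3β-hydroxy 6-ketone (19-OTBS; tert-butyl ester)
Conditions: PPTS (0.2 equiv), MeOH–CH2Cl2, 0 °C
Reagents that add atoms: none
Why: Acid-catalysed methanolysis distinguishes the two silyl ethers, the triethylsilyl ether being cleaved far faster than the tert-butyldimethylsilyl ether on the neopentyl O19; the β,γ-enone and the tert-butyl ester should tolerate PPTS at 0 °C.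

Step 16
Reactants: 24 3β-hydroxy 6-ketone
Product: 25 3,6-diketone (19-OTBS; tert-butyl ester)
Conditions: Dess–Martin periodinane, NaHCO3, CH2Cl2, 0 → 25 °C
Reagents that add atoms: none
Why: Buffered Dess–Martin oxidation gives the C3 ketone without acid or base that could move the C8=C9 alkene; C4 is quaternary, so the β-silyloxy ketone cannot eliminate.

Step 17
Reactants: 25 3,6-diketone
Product: 26 3α,6β-diol (19-OTBS; tert-butyl ester)
Conditions: LiBH(sec-Bu)3 (3 equiv), THF, −78 → −40 °C; then H2O
Reagents that add atoms: none
Why: The bulky trialkylborohydride should attack both ketones along the equatorial trajectory: at C3 from the β face of the 4,4-disubstituted cyclohexanone, giving the axial 3α-alcohol as known for 3-oxo triterpenoids, and at C6 from the α face, the β face being closed by the syn-axial C19 and C20 groups, giving the axial 6β-alcohol. At low temperature the β,β-disubstituted enoate and the tert-butyl ester should not be reduced.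

Step 18
Reactants: 26 3α,6β-diol
Product: 27 3α,6β,19-triol (tert-butyl ester)
Conditions: HF·pyridine, pyridine, THF, 0 → 25 °C
Reagents that add atoms: none
Why: Fluoride cleavage of the remaining silyl ether under pyridine-buffered conditions frees the C19 alcohol without acid-induced dehydration of the homoallylic 6β-alcohol; the tert-butyl ester is stable to HF·pyridine.

Step 19
Reactants: 27 3α,6β,19-triol
Product: 28 3α,19-bis(3-methylbutanoate) with free 6β-hydroxyl (tert-butyl ester)
Conditions: (i-PrCH2CO)2O (4 equiv), DMAP (0.2 equiv), pyridine, CH2Cl2, 0 → 25 °C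
Reagents that add atoms: 3-methylbutanoic anhydride, CC(C)CC(=O)OC(=O)CC(C)C
Why: DMAP-catalysed acylation should esterify the primary C19 alcohol and the axial 3α-alcohol, while the 6β-alcohol, syn-axial to both C19 and C20 (the situation of an 11β-hydroxy steroid), should stay free under these mild conditions.

Step 20
Reactants: 28 3α,19-bis(3-methylbutanoate) tert-butyl ester
Product: 30 target acid (3α,19-bis-isovalerate; 6β-OH), via bis(trimethylsilyl) derivative 29 (not isolated)
Conditions: Me3SiOTf (4 equiv), 2,6-lutidine (6 equiv), CH2Cl2, 0 °C; then aq. citric acid, THF, 25 °C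
Reagents that add atoms: none
Why: A silyl triflate with a hindered pyridine base converts a tert-butyl ester into the silyl ester with loss of isobutene under non-protic conditions, which avoids protonation of the tetrasubstituted alkene and hydrolysis of the isovalerates; the transient silyl groups on O15 and O6 are hydrolysed on mild aqueous acid work-up.

## Compound list

1 | 2-methylcyclohexane-1,3-dione | CC1C(=O)CCCC1=O | starting material
2 | formaldehyde (37 % aqueous solution) | C=O | starting material
3 | 2-(hydroxymethyl)-2-methylcyclohexane-1,3-dione | CC1(CO)C(=O)CCCC1=O | intermediate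
4 | 2-{[tert-butyl(dimethyl)silyl]oxymethyl}-2-methylcyclohexane-1,3-dione | CC1(CO[Si](C)(C)C(C)(C)C)C(=O)CCCC1=O | intermediate
5 | (2S,3S)-2-{[tert-butyl(dimethyl)silyl]oxymethyl}-3-hydroxy-2-methylcyclohexan-1-one (OH cis to CH2OTBS) | O=C1CCC[C@H](O)[C@]1(C)CO[Si](C)(C)C(C)(C)C | intermediate
6 | (2S,3S)-2-{[tert-butyl(dimethyl)silyl]oxymethyl}-2-methyl-3-(triethylsilyloxy)cyclohexan-1-one | O=C1CCC[C@H](O[Si](CC)(CC)CC)[C@]1(C)CO[Si](C)(C)C(C)(C)C | intermediate
7 | (2S,3S,6RS)-2-{[tert-butyl(dimethyl)silyl]oxymethyl}-2,6-dimethyl-3-(triethylsilyloxy)cyclohexan-1-one | O=C1C(C)CC[C@H](O[Si](CC)(CC)CC)[C@]1(C)CO[Si](C)(C)C(C)(C)C | intermediate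
8 | (5S,6S)-6-{[tert-butyl(dimethyl)silyl]oxymethyl}-2,6-dimethyl-5-(triethylsilyloxy)cyclohex-1-en-1-yl trifluoromethanesulfonate | CC1=C(OS(=O)(=O)C(F)(F)F)[C@@](C)(CO[Si](C)(C)C(C)(C)C)[C@@H](O[Si](CC)(CC)CC)CC1 | intermediate
9 | ring A alkene, tert-butyl{[(1S,6S)-1,3-dimethyl-6-(triethylsilyloxy)cyclohex-2-en-1-yl]methoxy}dimethylsilane (labdane C5=C10; 3β-OTES; 4β-CH2OTBS; 4α-CH3) | CC1=C[C@@](C)(CO[Si](C)(C)C(C)(C)C)[C@@H](O[Si](CC)(CC)CC)CC1 | intermediate
10 | 3-methylbut-2-enoyl chloride | CC(C)=CC(=O)Cl | starting material
11 | N,N,3-trimethylbut-2-enamide | CC(C)=CC(=O)N(C)C | intermediate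
12 | 1-bromo-2-chloroethane | ClCCBr | starting material
13 | 2-(2-chloroethyl)-N,N,3-trimethylbut-3-enamide (racemic) | C=C(C)C(CCCl)C(=O)N(C)C | intermediate
14 | keteniminium triflate, [2-(2-chloroethyl)-3-methylbuta-1,3-dien-1-ylidene]dimethylammonium trifluoromethanesulfonate | C=C(C)C(CCCl)=C=[N+](C)C.[O-]S(=O)(=O)C(F)(F)F | intermediate
15 | cyclobutaniminium triflate, the C6 N,N-dimethyliminium ion corresponding to 16 (C9 epimers) | C[N+](C)=C1[C@@H]2[C@@](C)(CO[Si](C)(C)C(C)(C)C)[C@@H](O[Si](CC)(CC)CC)CC[C@]2(C)C1(CCCl)C(C)=C.[O-]S(=O)(=O)C(F)(F)F | intermediate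
16 | cis-fused cyclobutanone, 8-(2-chloroethyl)-1,5-dimethyl-8-(prop-1-en-2-yl)-5-{[tert-butyl(dimethyl)silyl]oxymethyl}-4-(triethylsilyloxy)bicyclo[4.2.0]octan-7-one; labdane terms: C6 ketone, four-membered ring C5–C6–C9–C10, 3β-OTES, 4α-CH3, 4β-CH2OTBS, 5β-H, 10β-CH3, C9 epimers | O=C1[C@@H]2[C@@](C)(CO[Si](C)(C)C(C)(C)C)[C@@H](O[Si](CC)(CC)CC)CC[C@]2(C)C1(CCCl)C(C)=C | intermediate
17 | cis-fused 12-chloro-3β-(triethylsilyloxy)-19-[tert-butyl(dimethyl)silyloxy]-13,14,15,16-tetranorlabd-8(9)-en-6-one (5β-H, 10β-CH3) | CC1=C(CCCl)[C@@]2(C)CC[C@H](O[Si](CC)(CC)CC)[C@](C)(CO[Si](C)(C)C(C)(C)C)[C@H]2C(=O)C1 | intermediate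
18 | trans-fused 12-chloro-3β-(triethylsilyloxy)-19-[tert-butyl(dimethyl)silyloxy]-13,14,15,16-tetranorlabd-8(9)-en-6-one (5α-H, 10β-CH3) | CC1=C(CCCl)[C@@]2(C)CC[C@H](O[Si](CC)(CC)CC)[C@](C)(CO[Si](C)(C)C(C)(C)C)[C@@H]2C(=O)C1 | intermediate
19 | trans-fused 12-iodo-3β-(triethylsilyloxy)-19-[tert-butyl(dimethyl)silyloxy]-13,14,15,16-tetranorlabd-8(9)-en-6-one | CC1=C(CCI)[C@@]2(C)CC[C@H](O[Si](CC)(CC)CC)[C@](C)(CO[Si](C)(C)C(C)(C)C)[C@@H]2C(=O)C1 | intermediate
20 | tert-butyl 3-oxobutanoate | CC(=O)CC(=O)OC(C)(C)C | starting material
21 | tert-butyl (E)-3-(trifluoromethanesulfonyloxy)but-2-enoate | C/C(OS(=O)(=O)C(F)(F)F)=C\C(=O)OC(C)(C)C | intermediate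
22 | alkylzinc iodide, the C12–ZnI analogue of 19 | CC1=C(CC[Zn]I)[C@@]2(C)CC[C@H](O[Si](CC)(CC)CC)[C@](C)(CO[Si](C)(C)C(C)(C)C)[C@@H]2C(=O)C1 | intermediate
23 | tert-butyl (13E)-6-oxo-3β-(triethylsilyloxy)-19-[tert-butyl(dimethyl)silyloxy]labda-8(9),13-dien-15-oate | CC1=C(CC/C(C)=C/C(=O)OC(C)(C)C)[C@@]2(C)CC[C@H](O[Si](CC)(CC)CC)[C@](C)(CO[Si](C)(C)C(C)(C)C)[C@@H]2C(=O)C1 | intermediate
24 | tert-butyl (13E)-3β-hydroxy-6-oxo-19-[tert-butyl(dimethyl)silyloxy]labda-8(9),13-dien-15-oate | CC1=C(CC/C(C)=C/C(=O)OC(C)(C)C)[C@@]2(C)CC[C@H](O)[C@](C)(CO[Si](C)(C)C(C)(C)C)[C@@H]2C(=O)C1 | intermediate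
25 | tert-butyl (13E)-3,6-dioxo-19-[tert-butyl(dimethyl)silyloxy]labda-8(9),13-dien-15-oate | CC1=C(CC/C(C)=C/C(=O)OC(C)(C)C)[C@@]2(C)CCC(=O)[C@](C)(CO[Si](C)(C)C(C)(C)C)[C@@H]2C(=O)C1 | intermediate
26 | tert-butyl (13E)-3α,6β-dihydroxy-19-[tert-butyl(dimethyl)silyloxy]labda-8(9),13-dien-15-oate | CC1=C(CC/C(C)=C/C(=O)OC(C)(C)C)[C@@]2(C)CC[C@@H](O)[C@](C)(CO[Si](C)(C)C(C)(C)C)[C@@H]2[C@H](O)C1 | intermediate
27 | tert-butyl (13E)-3α,6β,19-trihydroxylabda-8(9),13-dien-15-oate | CC1=C(CC/C(C)=C/C(=O)OC(C)(C)C)[C@@]2(C)CC[C@@H](O)[C@](C)(CO)[C@@H]2[C@H](O)C1 | intermediate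
28 | tert-butyl (13E)-6β-hydroxy-3α,19-bis(3-methylbutanoyloxy)labda-8(9),13-dien-15-oate | CC1=C(CC/C(C)=C/C(=O)OC(C)(C)C)[C@@]2(C)CC[C@@H](OC(=O)CC(C)C)[C@](C)(COC(=O)CC(C)C)[C@@H]2[C@H](O)C1 | intermediate
29 | trimethylsilyl (13E)-3α,19-bis(3-methylbutanoyloxy)-6β-(trimethylsilyloxy)labda-8(9),13-dien-15-oate | CC1=C(CC/C(C)=C/C(=O)O[Si](C)(C)C)[C@@]2(C)CC[C@@H](OC(=O)CC(C)C)[C@](C)(COC(=O)CC(C)C)[C@@H]2[C@H](O[Si](C)(C)C)C1 | intermediate
30 | (13E)-6β-hydroxy-3α,19-bis(3-methylbutanoyloxy)labda-8(9),13-dien-15-oic acid (CNP0333611.1) | CC1=C(CC/C(C)=C/C(=O)O)[C@@]2(C)CC[C@@H](OC(=O)CC(C)C)[C@](C)(COC(=O)CC(C)C)[C@@H]2[C@H](O)C1 | target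

## Step count and least certain steps

Total step count: 20. Longest linear sequence: 17 steps (1–7, 10–12, 14–20). Steps 8–9 (amide 13) and step 13 (enol triflate 21) are side branches.

**Step 11 (key step).** In the photochemical stage, loss of CO from the acyl radical, cycloreversion of the excited cyclobutanone and photoreversal at high conversion compete with recombination at C7. In the base stage, which is the more likely problem, the C8=C9 alkene may migrate into conjugation with the C6 carbonyl. The C7 hydrogens (α to the ketone and allylic) are removed faster than the hindered C5 hydrogen, and the conjugated enone is the thermodynamic sink.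

Fallback (sets out from 16, returns at 18): irradiate as in step 11, then give up the kinetic distinction. Base (catalytic NaOMe in MeOH, 25 °C) carries the material to the thermodynamic product, the trans-fused conjugated 12-chloro-7-en-6-one F1 (C5 equilibrated, C9 epimers). Soft, equilibrating enolisation (Me3SiOTf, Et3N, CH2Cl2) converts it into the fully endocyclic 6-(trimethylsilyloxy)-6,8(9)-diene F2. Buffered fluoride (Bu4NF–AcOH, −78 °C) protodesilylates this, and kinetic protonation at C7 should return the β,γ-unsaturated ketone 18. This is the known deconjugation of enones through their dienol derivatives, and the chloride should tolerate all three operations.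

**Step 10.** The intermolecular cycloaddition may be slow, because two adjacent quaternary carbons (C9, C10) are formed next to quaternary C4. Keteniminium ion 14 may instead react with the isopropenyl group of not yet activated 13, or close at C7 to a six-membered iminium ion. Facial selectivity may be insufficient, since the α-face preference rests only on the pseudoaxial CH2OTBS arm.

Fallback (sets out from 9 and 11, returns at 16): generate the less hindered vinylketeniminium ion directly from 11 (Tf2O, collidine, γ-deprotonation), which carries hydrogen where 14 carries the chloroethyl group. Cycloaddition with 9 and hydrolysis should give the cis-fused 9-isopropenyl cyclobutanone with C9–H F3. Deprotonation at C9 (the allylic α-position; C5–H is hindered) with LiN(i-Pr)2 and α-alkylation of the dienolate with 2-chloroethyl trifluoromethanesulfonate then install the stub and lead to 16.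

**Step 17.** Reduction at the hindered C6 carbonyl may be incomplete, with enolisation by the basic hydride in place of addition, or hydride may arrive at C3 from the wrong face.

Fallback (sets out from 25, returns at 27): remove the C19 silyl group first (HF·pyridine) to give the 19-hydroxy-3,6-dione F4. Reduce C3 by intramolecular hydride delivery from the C19 alkoxyborohydride (Me4NBH(OAc)3, MeCN–AcOH, −20 °C; Evans–Saksena reduction). This can only reach the β face of C3 and should give the 3α,19-dihydroxy-6-ketone F5. Reduce the C6 ketone with NaBH4 (small hydride, α-face attack) to reach 27.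

**Step 19.** Chemoselectivity may be lost: the 6β-hydroxyl may be acylated under the forcing that the hindered axial 3α-hydroxyl may require, or an acyl group may migrate from O19 to O6.

Fallback (sets out from 25, returns at 28): proceed through F4 and F5 as described for step 17. Acylate F5 while C6 is still a ketone ((i-PrCH2CO)2O, DMAP, pyridine) to give the 6-oxo-3α,19-bis(3-methylbutanoate) F6. Reduce the C6 ketone last with NaBH4 in MeOH at 0 °C, which leaves the esters alone and gives 28 directly.

Further compounds

F1 | step 11 | trans-fused 12-chloro-3β-(triethylsilyloxy)-19-[tert-butyl(dimethyl)silyloxy]-13,14,15,16-tetranorlabd-7-en-6-one (5α-H, C9 epimers) | CC1=CC(=O)[C@H]2[C@@](C)(CO[Si](C)(C)C(C)(C)C)[C@@H](O[Si](CC)(CC)CC)CC[C@]2(C)C1CCCl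
F2 | step 11 | 12-chloro-3β-(triethylsilyloxy)-19-[tert-butyl(dimethyl)silyloxy]-6-(trimethylsilyloxy)-13,14,15,16-tetranorlabda-6,8(9)-diene (5α-H) | CC1=C(CCCl)[C@@]2(C)CC[C@H](O[Si](CC)(CC)CC)[C@](C)(CO[Si](C)(C)C(C)(C)C)[C@@H]2C(O[Si](C)(C)C)=C1
F3 | step 10 | cis-fused 1,5-dimethyl-8-(prop-1-en-2-yl)-5-{[tert-butyl(dimethyl)silyl]oxymethyl}-4-(triethylsilyloxy)bicyclo[4.2.0]octan-7-one (C9–H, C9 epimers; otherwise as 16) | O=C1[C@@H]2[C@@](C)(CO[Si](C)(C)C(C)(C)C)[C@@H](O[Si](CC)(CC)CC)CC[C@]2(C)C1C(C)=C
F4 | step 17 | tert-butyl (13E)-19-hydroxy-3,6-dioxolabda-8(9),13-dien-15-oate | CC1=C(CC/C(C)=C/C(=O)OC(C)(C)C)[C@@]2(C)CCC(=O)[C@](C)(CO)[C@@H]2C(=O)C1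
F5 | step 17 | tert-butyl (13E)-3α,19-dihydroxy-6-oxolabda-8(9),13-dien-15-oate | CC1=C(CC/C(C)=C/C(=O)OC(C)(C)C)[C@@]2(C)CC[C@@H](O)[C@](C)(CO)[C@@H]2C(=O)C1
F6 | step 19 | tert-butyl (13E)-3α,19-bis(3-methylbutanoyloxy)-6-oxolabda-8(9),13-dien-15-oate | CC1=C(CC/C(C)=C/C(=O)OC(C)(C)C)[C@@]2(C)CC[C@@H](OC(=O)CC(C)C)[C@](C)(COC(=O)CC(C)C)[C@@H]2C(=O)C1
A1 | alternative 1 | 3-[2-(1-methyl-4-oxocyclohexa-2,5-dien-1-yl)-1,3-dioxolan-2-yl]propanal | O=CCCC1(OCCO1)C2(C)C=CC(=O)C=C2
A2 | alternative 1 | trans-fused 10-methyl-Δ1-decalin-3,6-dione with the C9 carbonyl masked as a dioxolane (5α-H, 10β-CH3) | O=C1CCC2(OCCO2)[C@@]3(C)C=CC(=O)C[C@H]13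
A3 | alternative 2 | ring A ethoxydiene, C7=C6(OEt)–C5=C10 with 10-CH3, 3β-OTES, 4α-CH3, 4β-CH2OTBS | C=C(OCC)C1=C(C)CC[C@H](O[Si](CC)(CC)CC)[C@]1(C)CO[Si](C)(C)C(C)(C)C
A4 | alternative 2 | ethyl but-2-ynoate | CC#CC(=O)OCC
A5 | alternative 2 | bicyclic cyclohexa-1,4-diene with C6 ethyl enol ether (C5=C6), C8=C9 alkene and C9 ethyl ester (3β-OTES, 19-OTBS, 10β-CH3) | CC1=C(C(=O)OCC)[C@@]2(C)CC[C@H](O[Si](CC)(CC)CC)[C@](C)(CO[Si](C)(C)C(C)(C)C)C2=C(OCC)C1
A6 | alternative 3 | tert-butyldimethylsilyl enol ether C6(OSi)=C7H2 of the ring A methyl ketone, C10 bearing β-methyl and prop-1-ynyl (5α-H, 3β-OTES, 19-OTBS) | CC#C[C@@]1(C)CC[C@H](O[Si](CC)(CC)CC)[C@](C)(CO[Si](C)(C)C(C)(C)C)[C@@H]1C(=C)O[Si](C)(C)C(C)(C)C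
A7 | alternative 3 | trans-fused 9-iodo-6-oxo-Δ8(9) decalin (3β-OTES, 19-OTBS) | CC1=C(I)[C@@]2(C)CC[C@H](O[Si](CC)(CC)CC)[C@](C)(CO[Si](C)(C)C(C)(C)C)[C@@H]2C(=O)C1
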